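Ring C of the naphthol half is disconnected at C1'–C8a'. C1' is at once alpha to the C2' oxygen, bonded to ring D at C8a', and the carbon that carries quinone C3, so it can act as a ketone enolate carbon. One palladium-catalysed intramolecular enolate arylation closes ring C and aromatises it to the 2'-naphthol. It also leaves the crowded C3–C1' axis and the 2'-OH/4'-OCH3 pattern complete. The precursor is an (E)-β-methoxy enone. C4' carries ring D (Br at C8a', MOM ether at C5'), and the C1' methylene carries plumbagin methyl ether masked as its bis-MOM hydroquinone.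

Key step: step 10

Assumption: the target SMILES fixes no sense of twist about the C3–C1' axis, so the racemic atropisomer is the goal.
Numbering: C1–C8a are the quinone half (rings A and B) and C1'–C8a' the naphthol half (rings C and D). Named as a 2-naphthyl substituent, the masked quinone has its OCH3 at C8, peri to the C1 oxygen that flanks the point of attachment.

Step 1
Reactants: 1 3-bromo-5-methylphenol
Product: 2 1-bromo-3-(methoxymethoxy)-5-methylbenzene
Conditions: NaH, MOMCl, THF, 0 °C to rt
Reagents that add atoms: chloromethyl methyl ether (MOMCl), COCCl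
Why: Williamson-type O-alkylation of the sodium phenoxide is reliable, and the MOM acetal is chosen because it directs the next metalation and later leaves under the same mild acid as the two hydroquinone acetals.

Step 2
Reactants: 2 1-bromo-3-(methoxymethoxy)-5-methylbenzene
Product: 5 2-bromo-6-(methoxymethoxy)-4-methylbenzaldehyde, via aryllithium 3 (not isolated), via lithium aminal alkoxide 4 (not isolated)
Conditions: LiN(i-Pr)2 (1.1 equiv), THF, −78 °C; DMF, −78 °C; AcOH quench
Reagents that add atoms: N,N-dimethylformamide, CN(C)C=O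
Why: Directed ortho-metalation: the C–H between OMOM (lithium coordination) and Br (inductive acidification) is the most acidic ring position, a lithium amide deprotonates without the bromine–lithium exchange an alkyllithium would cause, and at −78 °C aryllithium 3 is formylated by DMF faster than it loses LiBr, so the regiochemical ambiguity of formylating the free phenol is avoided.

Step 3
Reactants: 5 2-bromo-6-(methoxymethoxy)-4-methylbenzaldehyde
Product: 6 1-bromo-2-ethynyl-3-(methoxymethoxy)-5-methylbenzene
Conditions: dimethyl (1-diazo-2-oxopropyl)phosphonate, K2CO3, MeOH, 0 °C to rt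
Reagents that add atoms: dimethyl (1-diazo-2-oxopropyl)phosphonate, COP(=O)(OC)C(=[N+]=[N-])C(C)=O
Why: The Ohira–Bestmann modification of the Seyferth–Gilbert homologation converts the non-enolisable aldehyde into the terminal alkyne under carbonate in methanol, conditions that leave the aryl bromide and the MOM ether alone, whereas a Corey–Fuchs sequence would need butyllithium.

Step 4
Reactants: 7 plumbagin (5-hydroxy-2-methyl-1,4-naphthoquinone)
Product: 8 5-methoxy-2-methyl-1,4-naphthoquinone
Conditions: MeI, Ag2O, CH2Cl2, rt, dark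
Reagents that add atoms: iodomethane, CI
Why: Silver-oxide-mediated O-methylation (Purdie conditions) alkylates the hydrogen-bonded peri phenol without the strong base that would degrade the quinone.

Step 5
Reactants: 8 5-methoxy-2-methyl-1,4-naphthoquinone
Product: 10 3-bromo-5-methoxy-2-methyl-1,4-naphthoquinone, via trans-dibromide 9 (not isolated)
Conditions: Br2, NaOAc, AcOH, rt, dark
Reagents that add atoms: bromine, BrBr
Why: Electrophilic addition of bromine to the C2=C3 bond of ring B and acetate-induced loss of HBr (addition–elimination) put bromine on C3, the only free quinone position, while ring A is deactivated by both carbonyl groups.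

Step 6
Reactants: 10 3-bromo-5-methoxy-2-methyl-1,4-naphthoquinone
Product: 12 3-bromo-5-methoxy-1,4-bis(methoxymethoxy)-2-methylnaphthalene, via bromohydroquinone 11 (not isolated)
Conditions: Na2S2O4, EtOAc–H2O, rt; organic layer dried and carried on under Ar; NaH, MOMCl, DMF, 0 °C to rt
Reagents that add atoms: chloromethyl methyl ether (MOMCl), COCCl
Why: Dithionite reduction followed by double Williamson-type acetalisation under argon turns ring B into a bis-MOM hydroquinone that is inert to zinc, lithium and palladium reagents and can be unmasked later without an oxidant strong enough to harm rings C and D.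

Step 7
Reactants: 12 3-bromo-5-methoxy-1,4-bis(methoxymethoxy)-2-methylnaphthalene
Product: 13 2-[8-methoxy-1,4-bis(methoxymethoxy)-3-methylnaphthalen-2-yl]-1-(morpholin-4-yl)ethan-1-one
Conditions: Zn dust (Me3SiCl-activated), 4-(bromoacetyl)morpholine, THF, rt; then 12, {[P(t-Bu)3]PdBr}2 (2.5 mol %), THF, 60 °C
Reagents that add atoms: 4-(bromoacetyl)morpholine, O=C(CBr)N1CCOCC1
Why: Negishi-type cross-coupling of a Reformatsky reagent (palladium-catalysed alpha-arylation of a zinc amide enolate) runs under nearly neutral conditions, the small CH2 nucleophile and the bulky electron-rich phosphine cope with the two ortho substituents, and the morpholine amide arrives directly as the acyl donor for step 8.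

Step 8
Reactants: 6 1-bromo-2-ethynyl-3-(methoxymethoxy)-5-methylbenzene; 13 2-[8-methoxy-1,4-bis(methoxymethoxy)-3-methylnaphthalen-2-yl]-1-(morpholin-4-yl)ethan-1-one
Product: 16 4-[2-bromo-6-(methoxymethoxy)-4-methylphenyl]-1-[8-methoxy-1,4-bis(methoxymethoxy)-3-methylnaphthalen-2-yl]but-3-yn-2-one, via lithium acetylide 14 (not isolated), via lithium aminal alkoxide 15 (not isolated)
Conditions: 6 (1.3 equiv), LiN(i-Pr)2 (1.25 equiv), THF, −78 °C; 13, −78 to 0 °C; inverse quench into cold 1 M aq HCl–Et2O
Reagents that add atoms: none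
Why: Weinreb-type ketone synthesis with a morpholine amide: acetylide 14 adds only once because alkoxide 15 does not collapse before the quench, the lithium amide base spares the aryl bromide, and pouring into cold acid protonates morpholine and diisopropylamine before they can add to the ynone.

Step 9
Reactants: 16 4-[2-bromo-6-(methoxymethoxy)-4-methylphenyl]-1-[8-methoxy-1,4-bis(methoxymethoxy)-3-methylnaphthalen-2-yl]but-3-yn-2-one
Product: 18 (E)-4-[2-bromo-6-(methoxymethoxy)-4-methylphenyl]-4-methoxy-1-[8-methoxy-1,4-bis(methoxymethoxy)-3-methylnaphthalen-2-yl]but-3-en-2-one, via Z isomer 17 (not isolated)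
Conditions: NaOMe (0.3 equiv), MeOH–THF, 0 to 40 °C until the isomer composition no longer changes
Reagents that add atoms: methanol, CO
Why: Base-catalysed oxa-Michael addition places OCH3 only on the beta carbon C4', which differentiates the two ring C oxygens before the ring exists, and because methoxide addition is reversible the Z isomer 17 should drain into the E isomer, where OCH3 faces the small vinyl hydrogen and the twisted ring D lies on the carbonyl side.

Step 10
Reactants: 18 (E)-4-[2-bromo-6-(methoxymethoxy)-4-methylphenyl]-4-methoxy-1-[8-methoxy-1,4-bis(methoxymethoxy)-3-methylnaphthalen-2-yl]but-3-en-2-one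
Product: 20 1-[8-methoxy-1,4-bis(methoxymethoxy)-3-methylnaphthalen-2-yl]-4-methoxy-5-(methoxymethoxy)-7-methylnaphthalen-2-ol (racemic axis), via keto tautomer 19 (not isolated)
Conditions: Pd(OAc)2 (10 mol %), P(t-Bu)3·HBF4 (20 mol %), K3PO4 (3 equiv), degassed toluene, 100 °C, Ar
Reagents that add atoms: none
Why: Pd(OAc)2 is reduced in the flask to a zerovalent palladium–P(t-Bu)3 species that inserts into the C8a'–Br bond of ring D, K3PO4 deprotonates the C1' methylene (benzylic, alpha to C2'=O and the only enolisable site), the enolate replaces bromide on palladium, and C–C reductive elimination from the C-bound seven-membered palladacycle forms C1'–C8a'. The closest known reaction type is the palladium-catalysed intramolecular alpha-arylation of ketone enolates with aryl bromides in its naphthol-forming variant. Ring C closes as a six-membered carbocycle in a 6-(enolendo) mode, and dienone 19 enolises at once to naphthol 20, an irreversible aromatisation. No lasting stereocentre arises, since the transient C1' centre of 19 is erased by enolisation and the C3–C1' axis forms as a racemate. The step needs C- over O-arylation, ring closure over hydrodebromination and an alkene that holds ring D beside the carbonyl: the soft aryl-stabilised enolate carbon and the bulky electron-rich phosphine favour C–C reductive elimination, intramolecularity offsets the crowding at C1', and the E geometry fixed in step 9 brings C8a' within reach of C1' while keeping C3'–H away from palladium. The weak, non-nucleophilic phosphate base leaves the vinylogous ester and all three MOM ethers untouched.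

Step 11
Reactants: 20 1-[8-methoxy-1,4-bis(methoxymethoxy)-3-methylnaphthalen-2-yl]-4-methoxy-5-(methoxymethoxy)-7-methylnaphthalen-2-ol
Product: 22 3-(2,5-dihydroxy-4-methoxy-7-methylnaphthalen-1-yl)-5-methoxy-2-methyl-1,4-naphthoquinone (target), via free hydroquinone 21 (not isolated)
Conditions: HCl (1 M), MeOH–THF, Ar, 40 °C; then EtOAc–pH 7 buffer (NaH2PO4/Na2HPO4), air, rt
Reagents that add atoms: none
Why: Acid-catalysed transacetalisation to dimethoxymethane removes all three MOM groups while methanol traps the formaldehyde equivalent away from nucleophilic C3' and makes any exchange at C4'–OCH3 degenerate (dilute acid and mild warming keep acid-catalysed etherification of the hindered 2'-OH slow), and the electron-rich 2,3-disubstituted hydroquinone 21 then autoxidises in air to the quinone without touching rings C and D.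

Compound list
1 | 3-bromo-5-methylphenol | Cc1cc(O)cc(Br)c1 | starting material
2 | 1-bromo-3-(methoxymethoxy)-5-methylbenzene | COCOc1cc(C)cc(Br)c1 | intermediate
3 | [2-bromo-6-(methoxymethoxy)-4-methylphenyl]lithium | [Li]c1c(Br)cc(C)cc1OCOC | intermediate
4 | lithium [2-bromo-6-(methoxymethoxy)-4-methylphenyl](dimethylamino)methanolate (racemic) | [Li]OC(N(C)C)c1c(Br)cc(C)cc1OCOC | intermediate
5 | 2-bromo-6-(methoxymethoxy)-4-methylbenzaldehyde | O=Cc1c(Br)cc(C)cc1OCOC | intermediate
6 | 1-bromo-2-ethynyl-3-(methoxymethoxy)-5-methylbenzene | C#Cc1c(Br)cc(C)cc1OCOC | intermediate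
7 | plumbagin (5-hydroxy-2-methyl-1,4-naphthoquinone) | CC1=CC(=O)c2c(O)cccc2C1=O | starting material
8 | 5-methoxy-2-methyl-1,4-naphthoquinone | COc1cccc2c1C(=O)C=C(C)C2=O | intermediate
9 | trans-2,3-dibromo-5-methoxy-2-methyl-2,3-dihydronaphthalene-1,4-dione (racemic, one enantiomer drawn) | COc1cccc2c1C(=O)[C@H](Br)[C@@](C)(Br)C2=O | intermediate
10 | 3-bromo-5-methoxy-2-methyl-1,4-naphthoquinone | COc1cccc2c1C(=O)C(Br)=C(C)C2=O | intermediate
11 | 3-bromo-5-methoxy-2-methylnaphthalene-1,4-diol | COc1cccc2c(O)c(C)c(Br)c(O)c12 | intermediate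
12 | 3-bromo-5-methoxy-1,4-bis(methoxymethoxy)-2-methylnaphthalene | COCOc1c(C)c(Br)c(OCOC)c2c(OC)cccc12 | intermediate
13 | 2-[8-methoxy-1,4-bis(methoxymethoxy)-3-methylnaphthalen-2-yl]-1-(morpholin-4-yl)ethan-1-one | COCOc1c(C)c(CC(=O)N2CCOCC2)c(OCOC)c2c(OC)cccc12 | intermediate
14 | {[2-bromo-6-(methoxymethoxy)-4-methylphenyl]ethynyl}lithium | [Li]C#Cc1c(Br)cc(C)cc1OCOC | intermediate
15 | lithium 4-[2-bromo-6-(methoxymethoxy)-4-methylphenyl]-1-[8-methoxy-1,4-bis(methoxymethoxy)-3-methylnaphthalen-2-yl]-2-(morpholin-4-yl)but-3-yn-2-olate (racemic) | [Li]OC(C#Cc1c(Br)cc(C)cc1OCOC)(Cc1c(C)c(OCOC)c2cccc(OC)c2c1OCOC)N1CCOCC1 | intermediate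
16 | 4-[2-bromo-6-(methoxymethoxy)-4-methylphenyl]-1-[8-methoxy-1,4-bis(methoxymethoxy)-3-methylnaphthalen-2-yl]but-3-yn-2-one | COCOc1cc(C)cc(Br)c1C#CC(=O)Cc1c(C)c(OCOC)c2cccc(OC)c2c1OCOC | intermediate
17 | (Z)-4-[2-bromo-6-(methoxymethoxy)-4-methylphenyl]-4-methoxy-1-[8-methoxy-1,4-bis(methoxymethoxy)-3-methylnaphthalen-2-yl]but-3-en-2-one | CO/C(=C\C(=O)Cc1c(C)c(OCOC)c2cccc(OC)c2c1OCOC)c1c(Br)cc(C)cc1OCOC | intermediate
18 | (E)-4-[2-bromo-6-(methoxymethoxy)-4-methylphenyl]-4-methoxy-1-[8-methoxy-1,4-bis(methoxymethoxy)-3-methylnaphthalen-2-yl]but-3-en-2-one | CO/C(=C/C(=O)Cc1c(C)c(OCOC)c2cccc(OC)c2c1OCOC)c1c(Br)cc(C)cc1OCOC | intermediate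
19 | 1-[8-methoxy-1,4-bis(methoxymethoxy)-3-methylnaphthalen-2-yl]-4-methoxy-5-(methoxymethoxy)-7-methylnaphthalen-2(1H)-one (racemic) | COC1=CC(=O)C(c2c(C)c(OCOC)c3cccc(OC)c3c2OCOC)c2cc(C)cc(OCOC)c12 | intermediate
20 | 1-[8-methoxy-1,4-bis(methoxymethoxy)-3-methylnaphthalen-2-yl]-4-methoxy-5-(methoxymethoxy)-7-methylnaphthalen-2-ol (racemic axis) | COc1cc(O)c(-c2c(C)c(OCOC)c3cccc(OC)c3c2OCOC)c2cc(C)cc(OCOC)c12 | intermediate
21 | 3-(2,5-dihydroxy-4-methoxy-7-methylnaphthalen-1-yl)-5-methoxy-2-methylnaphthalene-1,4-diol | COc1cccc2c(O)c(C)c(-c3c(O)cc(OC)c4c(O)cc(C)cc34)c(O)c12 | intermediate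
22 | 3-(2,5-dihydroxy-4-methoxy-7-methylnaphthalen-1-yl)-5-methoxy-2-methyl-1,4-naphthoquinone (racemic axis) | COc1cccc2c1C(=O)C(c1c(O)cc(OC)c3c(O)cc(C)cc13)=C(C)C2=O | target

Total step count: 11
Longest linear sequence: 8 steps (steps 4–11, from plumbagin). The ring D branch (steps 1–3) joins at step 8.

Steps most likely to fail

1. Step 10. Reductive elimination at the crowded secondary enolate carbon may be too slow, so O-arylation of the enolate or hydrodebromination of ring D could take over.
- The fallback builds ring C on an unhindered ketone and makes the axis afterwards. It sets out from 6 and 12 and returns at 20.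
- Alkyne 6 is lithiated as in step 8 and acylated with 4-acetylmorpholine to give 4-[2-bromo-6-(methoxymethoxy)-4-methylphenyl]but-3-yn-2-one F1.
- NaOMe in MeOH converts this into (E)-4-[2-bromo-6-(methoxymethoxy)-4-methylphenyl]-4-methoxybut-3-en-2-one F2.
- The same palladium enolate arylation, now at a methyl carbon, gives 4-methoxy-5-(methoxymethoxy)-7-methylnaphthalen-2-ol F3.
- N-Iodosuccinimide iodinates the most activated position (ortho to OH, para to OCH3) to give 1-iodo-4-methoxy-5-(methoxymethoxy)-7-methylnaphthalen-2-ol F4.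
- Bromide 12 undergoes halogen–lithium exchange (n-BuLi, THF, −78 °C) and is trapped with 2-isopropoxy-4,4,5,5-tetramethyl-1,3,2-dioxaborolane. This gives 2-[8-methoxy-1,4-bis(methoxymethoxy)-3-methylnaphthalen-2-yl]-4,4,5,5-tetramethyl-1,3,2-dioxaborolane F5.
- Suzuki–Miyaura coupling of the two halves (Pd(OAc)2, SPhos, K3PO4, toluene–H2O, 100 °C) delivers 20.

2. Step 7. Oxidative addition and transmetalation at the electron-rich, doubly ortho-substituted C–Br bond may be sluggish, so the zinc enolate could be consumed by protonation before it couples.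
- The fallback replaces cross-coupling by carbanion chemistry. It sets out from 12 and returns at 13.
- Halogen–lithium exchange (n-BuLi, THF, −78 °C) and opening of ethylene oxide with BF3·OEt2 give 2-[8-methoxy-1,4-bis(methoxymethoxy)-3-methylnaphthalen-2-yl]ethan-1-ol F6.
- TEMPO/PhI(OAc)2 in MeCN–H2O oxidises it to [8-methoxy-1,4-bis(methoxymethoxy)-3-methylnaphthalen-2-yl]acetic acid F7.
- Carbodiimide coupling with morpholine (EDC·HCl, HOBt) gives 13.

3. Step 8. Deprotonation of the arylacetamide CH2 by the acetylide may compete with addition and stall the acylation. Conjugate addition of the released amines at the quench may also erode the ynone.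
- The fallback swaps acylation for addition followed by oxidation. It sets out from 13 and returns at 16.
- i-Bu2AlH (THF, −78 °C) reduces the morpholine amide to [8-methoxy-1,4-bis(methoxymethoxy)-3-methylnaphthalen-2-yl]acetaldehyde F8.
- Acetylide 14 adds to it at −78 °C (with CeCl3 if enolisation persists) to give racemic 4-[2-bromo-6-(methoxymethoxy)-4-methylphenyl]-1-[8-methoxy-1,4-bis(methoxymethoxy)-3-methylnaphthalen-2-yl]but-3-yn-2-ol F9.
- Dess–Martin periodinane buffered with NaHCO3 oxidises this to 16.

Further compounds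
F1 | step 10 | 4-[2-bromo-6-(methoxymethoxy)-4-methylphenyl]but-3-yn-2-one | CC(=O)C#Cc1c(Br)cc(C)cc1OCOC
F2 | step 10 | (E)-4-[2-bromo-6-(methoxymethoxy)-4-methylphenyl]-4-methoxybut-3-en-2-one | CO/C(=C/C(C)=O)c1c(Br)cc(C)cc1OCOC
F3 | step 10 | 4-methoxy-5-(methoxymethoxy)-7-methylnaphthalen-2-ol | COc1cc(O)cc2cc(C)cc(OCOC)c12
F4 | step 10 | 1-iodo-4-methoxy-5-(methoxymethoxy)-7-methylnaphthalen-2-ol | COc1cc(O)c(I)c2cc(C)cc(OCOC)c12
F5 | step 10 | 2-[8-methoxy-1,4-bis(methoxymethoxy)-3-methylnaphthalen-2-yl]-4,4,5,5-tetramethyl-1,3,2-dioxaborolane | COCOc1c(C)c(B2OC(C)(C)C(C)(C)O2)c(OCOC)c2c(OC)cccc12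
F6 | step 7 | 2-[8-methoxy-1,4-bis(methoxymethoxy)-3-methylnaphthalen-2-yl]ethan-1-ol | COCOc1c(C)c(CCO)c(OCOC)c2c(OC)cccc12
F7 | step 7 | [8-methoxy-1,4-bis(methoxymethoxy)-3-methylnaphthalen-2-yl]acetic acid | COCOc1c(C)c(CC(=O)O)c(OCOC)c2c(OC)cccc12
F8 | step 8 | [8-methoxy-1,4-bis(methoxymethoxy)-3-methylnaphthalen-2-yl]acetaldehyde | COCOc1c(C)c(CC=O)c(OCOC)c2c(OC)cccc12
F9 | step 8 | 4-[2-bromo-6-(methoxymethoxy)-4-methylphenyl]-1-[8-methoxy-1,4-bis(methoxymethoxy)-3-methylnaphthalen-2-yl]but-3-yn-2-ol (racemic) | COCOc1cc(C)cc(Br)c1C#CC(O)Cc1c(C)c(OCOC)c2cccc(OC)c2c1OCOC
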